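**Retrosynthetic overview**
- Ten-membered ring closed last at C2=C3 by intramolecular Knoevenagel condensation of a C2 aldehyde with a β-keto ester whose lactol form is already the C4 hemiketal.
- C3–C4 comes from Claisen addition of methyl acetate enolate to a butenolide; the urocanate is put on C8–OH just before.
- C7–C8 (key step): catalyst-controlled vinylogous Mukaiyama aldol of 2-silyloxy-5-methylfuran (from 2-methylfuran) with the ring A acetaldehyde. The furan loses its aromaticity, C7 and C8 are set together, and C4 arrives at the lactone oxidation level.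
- Ring A: (R)-cryptone, then a 3-(diethoxymethyl) enone, then CuH reduction/enolate alkylation (C1 arm cis to isopropyl, C10 arm trans to it), enol triflate and methyl coupling.
- Ring order: cyclohexene (ring A) first, the furanone second, the ten-membered carbocycle last; its closure also locks the bridging hemiketal.

Assumption: the SMILES is read literally, i.e. (1R,4R,7S,8S,10R,14R) in eunicellane numbering C1–C15, with the C1 arm cis to isopropyl and trans to the C10 arm on ring A; positions below use this numbering.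

**Route**

Step 1
Reactants: 1 3-methylbutanal; 2 but-3-en-2-one
Product: 4 (4R)-4-(propan-2-yl)cyclohex-2-en-1-one, via keto aldehyde 3 (not isolated)
Conditions: (R)-diphenylprolinol TMS ether (5 mol %), ethyl 3,4-dihydroxybenzoate (20 mol %), neat, 4 °C; then LiOH (10 mol %), i-PrOH, rt
Reagents that add atoms: none
Why: Enamine-catalysed Michael addition (the catalyst shields one enamine face and sets the isopropyl-bearing centre, C14) followed by intramolecular aldol condensation, an organocatalytic Robinson-type annulation.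

Step 2
Reactants: 4 (4R)-4-(propan-2-yl)cyclohex-2-en-1-one
Product: 6 (4R)-3-ethenyl-4-(propan-2-yl)cyclohex-2-en-1-one, via TMS enol ether 5 (not isolated)
Conditions: CH2=CHMgBr, CuBr·SMe2 (10 mol %), TMSCl, THF, −78 °C; then Pd(OAc)2 (10 mol %), O2 (1 atm), DMSO, rt
Reagents that add atoms: vinylmagnesium bromide C=C[Mg]Br
Why: Copper-catalysed 1,4-addition with silyl trapping gives the regiodefined enol ether and Saegusa–Ito oxidation restores the enone with the vinyl group on the β-carbon; the transient β-centre is erased and the γ-centre is untouched.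

Step 3
Reactants: 6 (4R)-3-ethenyl-4-(propan-2-yl)cyclohex-2-en-1-one
Product: 8 (4R)-3-(diethoxymethyl)-4-(propan-2-yl)cyclohex-2-en-1-one, via formyl enone 7 (not isolated)
Conditions: O3, CH2Cl2/EtOH, −78 °C (Sudan red end point); Me2S; then HC(OEt)3, TsOH (5 mol %), rt
Reagents that add atoms: triethyl orthoformate CCOC(OCC)OCC
Why: Chemoselective ozonolysis cleaves the terminal, electron-richer alkene of the dienone faster than the electron-poor ring enone, and the sensitive aldehyde is acetalised at once (acid-catalysed acetalisation).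

Step 4
Reactants: 8 (4R)-3-(diethoxymethyl)-4-(propan-2-yl)cyclohex-2-en-1-one
Product: 10 methyl 2-[(1R,2S,3R)-2-(diethoxymethyl)-6-oxo-3-(propan-2-yl)cyclohexyl]acetate, via PhMe2Si enol ether 9 (not isolated)
Conditions: [(Ph3P)CuH]6 (5 mol %), PhMe2SiH, toluene, rt; then MeLi, THF, −78 °C; BrCH2CO2Me, DMPU, −78 → −40 °C, cold quench
Reagents that add atoms: methyl bromoacetate COC(=O)CBr
Why: Tandem conjugate reduction–enolate alkylation: CuH delivers hydride to the β-carbon anti to the isopropyl group (held pseudoaxial by A(1,2) strain with the acetal), which puts the acetal cis to isopropyl (C1), and the regiodefined enolate freed by MeLi is alkylated axially, anti to the now axial acetal (C10 arm trans to the C1 arm).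

Step 5
Reactants: 10 methyl 2-[(1R,2S,3R)-2-(diethoxymethyl)-6-oxo-3-(propan-2-yl)cyclohexyl]acetate
Product: 11 methyl 2-[(1R,5R,6S)-6-(diethoxymethyl)-5-(propan-2-yl)-2-(trifluoromethanesulfonyloxy)cyclohex-2-en-1-yl]acetate
Conditions: LiN(i-Pr)2 (1.05 equiv), THF, −78 °C; PhNTf2, −78 → 0 °C
Reagents that add atoms: N-phenylbis(trifluoromethanesulfonimide) O=S(=O)(N(c1ccccc1)S(=O)(=O)C(F)(F)F)C(F)(F)F
Why: Kinetic enolisation occurs at the unhindered CH2 (the C10 methine has only a poorly aligned equatorial hydrogen), and O-sulfonylation gives the enol triflate that fixes the later C11=C12 position without epimerising C10.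

Step 6
Reactants: 11 the enol triflate
Product: 12 methyl 2-[(1R,5R,6S)-6-(diethoxymethyl)-2-methyl-5-(propan-2-yl)cyclohex-2-en-1-yl]acetate
Conditions: MeMgBr, Fe(acac)3 (5 mol %), THF/NMP, −30 °C
Reagents that add atoms: methylmagnesium bromide C[Mg]Br
Why: Iron-catalysed Kumada-type coupling of the alkenyl triflate is much faster than Grignard addition to the ester at this temperature and installs the vinylic methyl group.

Step 7
Reactants: 12 the ring A ester
Product: 13 2-[(1R,5R,6S)-6-(diethoxymethyl)-2-methyl-5-(propan-2-yl)cyclohex-2-en-1-yl]acetaldehyde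
Conditions: i-Bu2AlH (1.05 equiv), CH2Cl2, −78 °C; aqueous work-up
Reagents that add atoms: none
Why: Partial ester reduction stops at the tetrahedral aluminate at −78 °C and releases the C8 aldehyde on work-up; acetal and alkene are inert.

Step 8
Reactants: 14 2-methylfuran
Product: 15 trimethyl[(5-methylfuran-2-yl)oxy]silane
Conditions: n-BuLi, THF, 0 °C; then Me3SiOOSiMe3, −78 °C → rt; distillation
Reagents that add atoms: bis(trimethylsilyl) peroxide C[Si](C)(C)OO[Si](C)(C)C
Why: α-Lithiation at the free C5 position followed by electrophilic oxygenation of the furyllithium by the silyl peroxide gives the 2-silyloxyfuran directly (oxidation of an aryllithium with a peroxide).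

Step 9
Reactants: 13 the ring A acetaldehyde; 15 trimethyl[(5-methylfuran-2-yl)oxy]silane
Product: 17 (5S)-5-{(1S)-2-[(1R,5R,6S)-6-(diethoxymethyl)-2-methyl-5-(propan-2-yl)cyclohex-2-en-1-yl]-1-hydroxyethyl}-5-methylfuran-2(5H)-one, via TMS ether 16 (not isolated)
Conditions: Ti(Oi-Pr)4 (20 mol %), (R)-BINOL (20 mol %), Et2O, −20 °C; then Bu4NF, AcOH, THF, 0 °C
Reagents that add atoms: none
Why: Catalytic asymmetric vinylogous Mukaiyama aldol: the Ti(Oi-Pr)4/BINOL Lewis acid (enantiomer chosen to expose the Re face of the aldehyde, giving 8S) is attacked by the methyl-bearing C5 of the silyloxyfuran, which is dearomatised to the butenolide, and the open Lewis-acid transition state gives the like (7S,8S) pair of quaternary and carbinol centres.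

Step 10
Reactants: 18 1-methyl-1H-imidazole-4-carbaldehyde; 19 malonic acid
Product: 20 (2E)-3-(1-methyl-1H-imidazol-4-yl)prop-2-enoic acid
Conditions: pyridine, piperidine (cat.), 90 °C
Reagents that add atoms: none
Why: Knoevenagel–Doebner condensation with decarboxylation gives the (E)-acid under thermodynamic control.

Step 11
Reactants: 17 the butenolide alcohol; 20 the N-methylurocanic acid
Product: 21 (1S)-2-[(1R,5R,6S)-6-(diethoxymethyl)-2-methyl-5-(propan-2-yl)cyclohex-2-en-1-yl]-1-[(2S)-2-methyl-5-oxo-2,5-dihydrofuran-2-yl]ethyl (2E)-3-(1-methyl-1H-imidazol-4-yl)prop-2-enoate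
Conditions: EDC·HCl, DMAP (cat.), CH2Cl2, rt → 40 °C
Reagents that add atoms: none
Why: Steglich esterification acylates the only free hydroxyl with retention at C8 and also blocks translactonisation and later six-membered hemiketal formation.

Step 12
Reactants: 21 the butenolide urocanate
Product: 22 methyl 2-[(5S)-5-{(1S)-2-[(1R,5R,6S)-6-(diethoxymethyl)-2-methyl-5-(propan-2-yl)cyclohex-2-en-1-yl]-1-{[(2E)-3-(1-methyl-1H-imidazol-4-yl)prop-2-enoyl]oxy}ethyl}-2-hydroxy-5-methyl-2,5-dihydrofuran-2-yl]acetate (lactol, anomers)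
Conditions: MeOAc, LiN(i-Pr)2, THF, −78 °C; then 21, −78 °C; AcOH quench at −78 °C
Reagents that add atoms: methyl acetate COC(C)=O
Why: Claisen-type 1,2-addition of LiCH2CO2Me to the strained butenolide carbonyl (its β-carbon is shielded by the adjacent quaternary C7 and the hindered urocanate ester is far less electrophilic) gives a tetrahedral adduct that is protonated to the cyclic hemiketal form of the β-keto ester.

Step 13
Reactants: 22 the lactol β-keto ester
Product: 24 methyl (1R,4R,7S,8S,10R,14R)-4-hydroxy-7,11-dimethyl-8-{[(2E)-3-(1-methyl-1H-imidazol-4-yl)prop-2-enoyl]oxy}-14-(propan-2-yl)-4,7-epoxybicyclo[8.4.0]tetradeca-2,5,11-triene-3-carboxylate, via seco aldehyde 23 (not isolated)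
Conditions: AcOH/H2O (4:1), 40 °C; evaporate; then piperidine (30 mol %), 4 Å MS, toluene (1 mM), 50 °C
Reagents that add atoms: none
Why: Proposed new method: mild acetal hydrolysis frees the C2 aldehyde, and the β-keto ester (open form of the lactol) condenses with it under piperidinium acetate catalysis to close the ten-membered ring at C2=C3 reversibly, the ring imposing the in-ring cis arrangement of C1 and C4 and the hemiketal reclosing in the only bridged geometry (C3 and C8 cis on the dihydrofuran, which fixes C4); the closest known reaction type is the intermolecular Knoevenagel condensation of α-branched aldehydes with active-methylene esters.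

**Compound list**
1 | 3-methylbutanal | CC(C)CC=O | starting material
2 | but-3-en-2-one | CC(=O)C=C | starting material
3 | (2R)-5-oxo-2-(propan-2-yl)hexanal | O=C[C@H](CCC(C)=O)C(C)C | intermediate
4 | (4R)-4-(propan-2-yl)cyclohex-2-en-1-one | O=C1C=C[C@H](CC1)C(C)C | intermediate
5 | {[(3R,4R)-3-ethenyl-4-(propan-2-yl)cyclohex-1-en-1-yl]oxy}trimethylsilane | C=C[C@H]1C=C(O[Si](C)(C)C)CC[C@@H]1C(C)C | intermediate
6 | (4R)-3-ethenyl-4-(propan-2-yl)cyclohex-2-en-1-one | C=CC1=CC(=O)CC[C@@H]1C(C)C | intermediate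
7 | (6R)-3-oxo-6-(propan-2-yl)cyclohex-1-ene-1-carbaldehyde | O=CC1=CC(=O)CC[C@@H]1C(C)C | intermediate
8 | (4R)-3-(diethoxymethyl)-4-(propan-2-yl)cyclohex-2-en-1-one | CCOC(OCC)C1=CC(=O)CC[C@@H]1C(C)C | intermediate
9 | {[(3S,4R)-3-(diethoxymethyl)-4-(propan-2-yl)cyclohex-1-en-1-yl]oxy}dimethyl(phenyl)silane | CCOC(OCC)[C@@H]1C=C(O[Si](C)(C)c2ccccc2)CC[C@@H]1C(C)C | intermediate
10 | methyl 2-[(1R,2S,3R)-2-(diethoxymethyl)-6-oxo-3-(propan-2-yl)cyclohexyl]acetate | CCOC(OCC)[C@H]1[C@@H](C(C)C)CCC(=O)[C@@H]1CC(=O)OC | intermediate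
11 | methyl 2-[(1R,5R,6S)-6-(diethoxymethyl)-5-(propan-2-yl)-2-(trifluoromethanesulfonyloxy)cyclohex-2-en-1-yl]acetate | CCOC(OCC)[C@H]1[C@@H](C(C)C)CC=C(OS(=O)(=O)C(F)(F)F)[C@@H]1CC(=O)OC | intermediate
12 | methyl 2-[(1R,5R,6S)-6-(diethoxymethyl)-2-methyl-5-(propan-2-yl)cyclohex-2-en-1-yl]acetate | CCOC(OCC)[C@H]1[C@@H](C(C)C)CC=C(C)[C@@H]1CC(=O)OC | intermediate
13 | 2-[(1R,5R,6S)-6-(diethoxymethyl)-2-methyl-5-(propan-2-yl)cyclohex-2-en-1-yl]acetaldehyde | CCOC(OCC)[C@H]1[C@@H](C(C)C)CC=C(C)[C@@H]1CC=O | intermediate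
14 | 2-methylfuran | Cc1ccco1 | starting material
15 | trimethyl[(5-methylfuran-2-yl)oxy]silane | Cc1ccc(O[Si](C)(C)C)o1 | intermediate
16 | trimethylsilyl ether of 17 | CCOC(OCC)[C@H]1[C@@H](C(C)C)CC=C(C)[C@@H]1C[C@H](O[Si](C)(C)C)[C@]1(C)C=CC(=O)O1 | intermediate
17 | (5S)-5-{(1S)-2-[(1R,5R,6S)-6-(diethoxymethyl)-2-methyl-5-(propan-2-yl)cyclohex-2-en-1-yl]-1-hydroxyethyl}-5-methylfuran-2(5H)-one | CCOC(OCC)[C@H]1[C@@H](C(C)C)CC=C(C)[C@@H]1C[C@H](O)[C@]1(C)C=CC(=O)O1 | intermediate
18 | 1-methyl-1H-imidazole-4-carbaldehyde | Cn1cnc(C=O)c1 | starting material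
19 | malonic acid | OC(=O)CC(=O)O | starting material
20 | (2E)-3-(1-methyl-1H-imidazol-4-yl)prop-2-enoic acid | Cn1cnc(/C=C/C(=O)O)c1 | intermediate
21 | C8 N-methylurocanate of 17 | CCOC(OCC)[C@H]1[C@@H](C(C)C)CC=C(C)[C@@H]1C[C@H](OC(=O)/C=C/c1cn(C)cn1)[C@]1(C)C=CC(=O)O1 | intermediate
22 | lactol β-keto ester (methyl acetate adduct of 21, anomers) | CCOC(OCC)[C@H]1[C@@H](C(C)C)CC=C(C)[C@@H]1C[C@H](OC(=O)/C=C/c1cn(C)cn1)[C@]1(C)C=CC(O)(CC(=O)OC)O1 | intermediate
23 | C2 aldehyde of 22 ((1R,5R,6S)-6-formyl ring A) | O=C[C@H]1[C@@H](C(C)C)CC=C(C)[C@@H]1C[C@H](OC(=O)/C=C/c1cn(C)cn1)[C@]1(C)C=CC(O)(CC(=O)OC)O1 | intermediate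
24 | CNP0372023.1, methyl (1R,4R,7S,8S,10R,14R)-4-hydroxy-7,11-dimethyl-8-(N-methylurocanoyloxy)-14-(propan-2-yl)-4,7-epoxybicyclo[8.4.0]tetradeca-2,5,11-triene-3-carboxylate | COC(=O)/C1=C/[C@H]2[C@@H](C(C)C)CC=C(C)[C@@H]2C[C@H](OC(=O)/C=C/c2cn(C)cn2)[C@]2(C)C=C[C@@]1(O)O2 | target

**Step count and risks**
Total steps: 13. Longest linear sequence: 11 (steps 1–7, 9, 11, 12, 13).

Step 13 (ring closure). A ten-membered Knoevenagel closure has no direct precedent, and the α-branched aldehyde can epimerise at C1 through its enamine. The fallback sets out from 22 and comes back at 24. The lactol is dehydrated (MsCl, Et3N) to the push–pull enol ether F6, with the acetal untouched. TMSOTf and 2,6-di-tert-butylpyridine at high dilution (CH2Cl2, −78 °C) ionise the diethyl acetal to an oxocarbenium ion, which is captured by the nucleophilic C3 of the enol ether in a Mukaiyama–Prins-type closure that needs no free aldehyde and no amine. Aqueous work-up restores the hemiketal and gives the ethoxy macrocycle F7, and DBU eliminates ethanol (E1cB) to 24.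

Step 9 (aldol). The facial control by the catalyst should hold, but the like/unlike ratio for a γ-methyl silyloxyfuran on this aldehyde is uncertain. The fallback sets out from 13 and comes back at 17. If the unlike isomer dominates, the aldol is run with Ti(Oi-Pr)4/(S)-BINOL so that the quaternary centre is correct, giving the silyl ether F1 and, after the same desilylation, the anti aldol F2 (7S,8R). Dess–Martin oxidation gives the ketone F3, and NaBH4/CeCl3·7H2O in MeOH at −78 °C (polar Felkin–Anh addition anti to the lactone C–O bond) returns 17. C8 is then set by substrate-controlled reduction and not in the C–C bond-forming event.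

Step 12 (Claisen addition). Conjugate addition to the butenolide or attack on the urocanate could compete with 1,2-addition. The fallback sets out from 21 and comes back at 22. i-Bu2AlH (1.1 equiv, −78 °C) reduces the strained lactone to the lactol F4. LiCH2CO2Me (2.2 equiv) then adds to its open (Z)-hydroxy enal form, where only 1,2-addition to an aldehyde is asked for, giving the diol F5. MnO2 oxidises the allylic C4 carbinol and the ketone closes to 22.

**Further compounds**
F1 | step 9 | trimethylsilyl ether of F2 | CCOC(OCC)[C@H]1[C@@H](C(C)C)CC=C(C)[C@@H]1C[C@@H](O[Si](C)(C)C)[C@]1(C)C=CC(=O)O1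
F2 | step 9 | (5S)-5-{(1R)-2-[(1R,5R,6S)-6-(diethoxymethyl)-2-methyl-5-(propan-2-yl)cyclohex-2-en-1-yl]-1-hydroxyethyl}-5-methylfuran-2(5H)-one | CCOC(OCC)[C@H]1[C@@H](C(C)C)CC=C(C)[C@@H]1C[C@@H](O)[C@]1(C)C=CC(=O)O1
F3 | step 9 | (5S)-5-{2-[(1R,5R,6S)-6-(diethoxymethyl)-2-methyl-5-(propan-2-yl)cyclohex-2-en-1-yl]acetyl}-5-methylfuran-2(5H)-one | CCOC(OCC)[C@H]1[C@@H](C(C)C)CC=C(C)[C@@H]1CC(=O)[C@]1(C)C=CC(=O)O1
F4 | step 12 | lactol of 21 (5-hydroxy-2-methyl-2,5-dihydrofuran-2-yl, anomers) | CCOC(OCC)[C@H]1[C@@H](C(C)C)CC=C(C)[C@@H]1C[C@H](OC(=O)/C=C/c1cn(C)cn1)[C@]1(C)C=CC(O)O1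
F5 | step 12 | open (Z)-enediol β-hydroxy ester (C4 carbinol, C7 tertiary alcohol) | CCOC(OCC)[C@H]1[C@@H](C(C)C)CC=C(C)[C@@H]1C[C@H](OC(=O)/C=C/c1cn(C)cn1)[C@](O)(C)/C=C\C(O)CC(=O)OC
F6 | step 13 | anhydro form of 22, methyl 2-[5-methylfuran-2(5H)-ylidene]acetate enol ether | CCOC(OCC)[C@H]1[C@@H](C(C)C)CC=C(C)[C@@H]1C[C@H](OC(=O)/C=C/c1cn(C)cn1)[C@]1(C)C=CC(=CC(=O)OC)O1
F7 | step 13 | 2-ethoxy-2,3-dihydro derivative of 24 | COC(=O)C1C(OCC)[C@H]2[C@@H](C(C)C)CC=C(C)[C@@H]2C[C@H](OC(=O)/C=C/c2cn(C)cn2)[C@]2(C)C=C[C@@]1(O)O2
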